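Ring numbering used below: C1 = C(OH)CH3, C2 = CH carrying the chain, C3 = C(CH3)2, C4–C6 = CH2; C1' is the chain CH2 on C2, C2' the next CH2.

- Retrosynthesis: cut C1'–C2' (C10 ring sulfone + 12-bromofarnesyl unit, the three E alkenes ready-made from farnesol), then open the ring at C1–C6.
- Enabling feature: C1 is an oxygen-bearing carbon next to C2, and C2 sits between C1 and the quaternary C3. With C2 held as an exocyclic methylene, the open-chain C1–H (as its carbamate) is the only allylic, O-activated hydrogen, and C6 is an unbranched primary carbon that can ride on boron.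
- Forward: acid 1 → methyl ketone → Shapiro acylation → CBS reduction → carbamate → terminal hydroboration; the chain then closes by lithiation, capture by the tethered boronate (seven-membered boracycle) and a ring-contracting 1,2-metallate shift, then oxidation.
- The tertiary OH next delivers Si–H through a temporary oxasilolane ring to set C2; Tamao–Fleming oxidation, sulfide, sulfone, alkylation with the farnesyl bromide, desulfonylation and desilylation finish the route.
- Stereochemistry: C1 from the CBS reduction, relayed stereospecifically by the 1,2-shift; C2 from the O-tethered same-face hydrosilylation; alkene geometry from (2E,6E)-farnesol and an E-selective SeO2 oxidation.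

Key step: step 7

Remark: 1 and 18 are taken as commercial; the sulfone-bearing carbon of 22 and 23 is an epimer mixture, which is erased in step 16.

Step 1
Reactants: 1 2,2-dimethylpent-4-enoic acid
Product: 2 3,3-dimethylhex-5-en-2-one
Conditions: MeLi (2.2 equiv), Et2O, 0 °C → rt; inverse quench into cold 1 M HCl
Reagents that add atoms: methyllithium, [Li]C
Why: addition of methyllithium to the lithium carboxylate gives a dilithio gem-diolate that collapses to the methyl ketone only on work-up (ketone synthesis from a carboxylic acid and two equivalents of organolithium), and the quaternary alpha carbon suppresses over-addition.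

Step 2
Reactants: 2 3,3-dimethylhex-5-en-2-one
Product: 3 (E)-N'-(3,3-dimethylhex-5-en-2-ylidene)-2,4,6-tri(propan-2-yl)benzenesulfonohydrazide
Conditions: 2,4,6-tri(propan-2-yl)benzenesulfonohydrazide, cat. HCl, MeOH, rt
Reagents that add atoms: 2,4,6-tri(propan-2-yl)benzenesulfonohydrazide, NNS(=O)(=O)c1c(C(C)C)cc(C(C)C)cc1C(C)C
Why: acid-catalysed hydrazone formation prepares the Shapiro reaction, the sulfonamide nitrogen settling anti to the quaternary carbon and so syn to the methyl group that must be deprotonated.

Step 3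
Reactants: 3 (E)-N'-(3,3-dimethylhex-5-en-2-ylidene)-2,4,6-tri(propan-2-yl)benzenesulfonohydrazide
Product: 5 4,4-dimethyl-3-methylidenehept-6-en-2-one, via vinyllithium 4 (not isolated)
Conditions: n-BuLi (2.1 equiv), TMEDA, THF, −78 → 0 °C; then N-methoxy-N-methylacetamide, −78 °C → rt; 1 M HCl
Reagents that add atoms: N-methoxy-N-methylacetamide, CC(=O)N(C)OC
Why: Shapiro reaction (deprotonation at N–H and at the only alpha C–H, loss of sulfinate and N2) gives the 1,1-disubstituted vinyllithium, which is acylated by the N-methoxy-N-methylamide through a chelated tetrahedral intermediate that prevents over-addition.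

Step 4
Reactants: 5 4,4-dimethyl-3-methylidenehept-6-en-2-one
Product: 6 (2R)-4,4-dimethyl-3-methylidenehept-6-en-2-ol
Conditions: (S)-Me-CBS oxazaborolidine [(3aS)-1-methyl-3,3-diphenyltetrahydro-1H,3H-pyrrolo[1,2-c][1,3,2]oxazaborole] (20 mol%), catecholborane (1.5 equiv), toluene, −78 °C; then MeOH, aqueous wash
Reagents that add atoms: none
Why: Corey–Bakshi–Shibata reduction of a methyl alkenyl ketone, in which the oxazaborolidine binds the carbonyl anti to the large 1-substituted vinyl group and delivers hydride to one face, so the (S)-catalyst should give the (R)-alcohol; catecholborane at −78 °C leaves both C=C bonds alone.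

Step 5
Reactants: 6 (2R)-4,4-dimethyl-3-methylidenehept-6-en-2-ol
Product: 7 (2R)-4,4-dimethyl-3-methylidenehept-6-en-2-yl N,N-di(propan-2-yl)carbamate
Conditions: NaH, N,N-di(propan-2-yl)carbamoyl chloride, THF, 0 → 60 °C
Reagents that add atoms: N,N-di(propan-2-yl)carbamoyl chloride, CC(C)N(C(C)C)C(Cl)=O
Why: O-acylation of the sodium alkoxide installs the carbamate that later directs and acidifies removal of the carbinol hydrogen and serves as the leaving group, without touching the stereocentre.

Step 6
Reactants: 7 (2R)-4,4-dimethyl-3-methylidenehept-6-en-2-yl N,N-di(propan-2-yl)carbamate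
Product: 8 (2R)-4,4-dimethyl-3-methylidene-7-(4,4,5,5-tetramethyl-1,3,2-dioxaborolan-2-yl)heptan-2-yl N,N-di(propan-2-yl)carbamate
Conditions: pinacolborane (1.2 equiv), [Ir(cod)Cl]2 (1.5 mol%), dppe (3 mol%), CH2Cl2, rt
Reagents that add atoms: 4,4,5,5-tetramethyl-1,3,2-dioxaborolane (pinacolborane), CC1(C)OBOC1(C)C
Why: iridium-catalysed anti-Markovnikov hydroboration is selective for the monosubstituted terminal alkene, the 1,1-disubstituted alkene between the quaternary carbon and the carbamate carbon being far slower.

Step 7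
Reactants: 8 (2R)-4,4-dimethyl-3-methylidene-7-(4,4,5,5-tetramethyl-1,3,2-dioxaborolan-2-yl)heptan-2-yl N,N-di(propan-2-yl)carbamate
Product: 12 (1S)-1,3,3-trimethyl-2-methylidenecyclohexan-1-ol, via lithiated carbamate 9 (not isolated), via cyclic boronate complex 10 (not isolated), via tertiary boronic ester 11 (not isolated)
Conditions: lithium 2,2,6,6-tetramethylpiperidide (1.3 equiv, slow addition), TMEDA, Et2O (0.02 M), −78 °C, then 35 °C; then 2 M NaOH, 30% H2O2, THF, 0 °C
Reagents that add atoms: hydrogen peroxide, OO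
Why: Proposed new method: the hindered amide base, which does not bind the pinacol boronate, removes the carbamate-bearing C–H (the only allylic hydrogen, since the other allylic carbon is quaternary) and the lithium carbenoid 9 is captured at once by the tethered boronate to give the seven-membered boronate complex 10, whose endocyclic B–CH2 bond migrates anti to the carbamate and expels it, forming the C1–C6 bond before C–B is oxidised to C–OH. The closest known reaction types are the lithiation–borylation of secondary allylic carbamates with external boronic esters and its in situ variant (amide base with the boronic ester present) for secondary benzylic carbamates; what is new is capture by a boronate held in the same molecule. The cyclohexane is closed by ring contraction of the seven-membered boracycle, formally a 6-exo-tet displacement of the carbamate at the carbenoid carbon by the C–B sigma bond. The new quaternary stereocentre is controlled by the CBS-derived centre of 8 through lithiation and borylation with retention, migration with inversion at carbon and oxidation with retention, so that (R)-8 should give (S)-12. The step needs boron capture at the oxygen-bearing end of the allyl anion and within one molecule; the carbamate holds lithium at that carbon, a complex formed at the CH2 end has no adjacent leaving group and can revert, and high dilution disfavours capture between molecules.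

Step 8
Reactants: 12 (1S)-1,3,3-trimethyl-2-methylidenecyclohexan-1-ol
Product: 14 (3aS,7aS)-2,2,4,4,7a-pentamethyloctahydro-1,2-benzoxasilole, via hydridosilyl ether 13 (not isolated)
Conditions: chlorodimethylsilane, Et3N, DMAP (cat.), CH2Cl2, 0 °C; filter; then H2PtCl6·6H2O (0.5 mol%), toluene, 60 °C
Reagents that add atoms: chlorodimethylsilane, C[SiH](C)Cl
Why: silylation followed by platinum-catalysed intramolecular hydrosilylation (the 5-endo mode known for allylic alcohols) puts Si on the exocyclic CH2 and H on C2, and because silicon is tied to the C1 oxygen the hydrogen should arrive on the face of that oxygen, setting C2 with H cis to O in a trans-fused oxasilolane.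

Step 9
Reactants: 14 (3aS,7aS)-2,2,4,4,7a-pentamethyloctahydro-1,2-benzoxasilole
Product: 15 (1S,2R)-2-(hydroxymethyl)-1,3,3-trimethylcyclohexan-1-ol
Conditions: KF, KHCO3, 30% H2O2, THF/MeOH (1:1), rt → 40 °C
Reagents that add atoms: hydrogen peroxide, OO
Why: Tamao–Fleming oxidation replaces C–Si by C–OH and frees the tertiary alcohol, removing the temporary ring without touching either stereocentre.

Step 10
Reactants: 15 (1S,2R)-2-(hydroxymethyl)-1,3,3-trimethylcyclohexan-1-ol
Product: 16 (1S,2S)-1,3,3-trimethyl-2-[(phenylsulfanyl)methyl]cyclohexan-1-ol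
Conditions: PhSSPh, n-Bu3P, pyridine, rt → 50 °C
Reagents that add atoms: diphenyl disulfide, c1ccc(SSc2ccccc2)cc1
Why: Hata reaction (phosphine–disulfide activation, then SN2 displacement of the oxyphosphonium by thiophenolate) converts only the primary alcohol, the tertiary one being too hindered to be activated.

Step 11
Reactants: 16 (1S,2S)-1,3,3-trimethyl-2-[(phenylsulfanyl)methyl]cyclohexan-1-ol
Product: 17 (1S,2S)-2-[(benzenesulfonyl)methyl]-1,3,3-trimethylcyclohexan-1-ol
Conditions: (NH4)6Mo7O24·4H2O (10 mol%), 30% H2O2, EtOH, 0 °C → rt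
Reagents that add atoms: hydrogen peroxide, OO
Why: molybdate-catalysed peroxide oxidation takes the sulfide to the sulfone, with no alkene present and the tertiary alcohol inert.

Step 12
Reactants: 18 (2E,6E)-farnesol
Product: 19 tert-butyl(dimethyl){[(2E,6E)-3,7,11-trimethyldodeca-2,6,10-trien-1-yl]oxy}silane
Conditions: TBSCl, imidazole, DMF, rt
Reagents that add atoms: tert-butylchlorodimethylsilane, CC(C)(C)[Si](C)(C)Cl
Why: imidazole-promoted silylation protects the primary allylic alcohol against the organolithium and sodium amalgam steps.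

Step 13
Reactants: 19 tert-butyl(dimethyl){[(2E,6E)-3,7,11-trimethyldodeca-2,6,10-trien-1-yl]oxy}silane
Product: 20 (2E,6E,10E)-12-{[tert-butyl(dimethyl)silyl]oxy}-2,6,10-trimethyldodeca-2,6,10-trien-1-ol
Conditions: SeO2 (0.3 equiv), t-BuOOH (3 equiv), salicylic acid (0.1 equiv), CH2Cl2, 0 °C → rt
Reagents that add atoms: tert-butyl hydroperoxide, CC(C)(C)OO
Why: SeO2-catalysed allylic oxidation (ene reaction, then [2,3]-sigmatropic shift) attacks the terminal isopropylidene group and hydroxylates its (E)-methyl group, giving the (E)-allylic alcohol.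

Step 14
Reactants: 20 (2E,6E,10E)-12-{[tert-butyl(dimethyl)silyl]oxy}-2,6,10-trimethyldodeca-2,6,10-trien-1-ol
Product: 21 tert-butyl{[(2E,6E,10E)-12-bromo-3,7,11-trimethyldodeca-2,6,10-trien-1-yl]oxy}dimethylsilane
Conditions: CBr4, PPh3, CH2Cl2, −20 → 0 °C
Reagents that add atoms: tetrabromomethane, BrC(Br)(Br)Br
Why: Appel reaction gives the primary allylic bromide by SN2 displacement of the oxyphosphonium at low temperature, with the (E)-alkene retained and no allylic transposition.

Step 15
Reactants: 17 (1S,2S)-2-[(benzenesulfonyl)methyl]-1,3,3-trimethylcyclohexan-1-ol; 21 tert-butyl{[(2E,6E,10E)-12-bromo-3,7,11-trimethyldodeca-2,6,10-trien-1-yl]oxy}dimethylsilane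
Product: 23 (1S,2S)-2-[(3E,7E,11E)-1-(benzenesulfonyl)-13-{[tert-butyl(dimethyl)silyl]oxy}-3,7,11-trimethyltrideca-3,7,11-trien-1-yl]-1,3,3-trimethylcyclohexan-1-ol (epimers at the sulfone carbon), via dilithio sulfone 22 (not isolated)
Conditions: n-BuLi (2.2 equiv), THF/DMPU, −78 → −20 °C; then 21, −78 → −40 °C; H2O
Reagents that add atoms: none
Why: alkylation of the alpha-sulfonyl carbanion (alkoxide formed first, carbanion second) with the primary allylic bromide by SN2 joins ring and chain at a saturated carbon, so all three (E)-alkenes are carried over unchanged.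

Step 16
Reactants: 23 (1S,2S)-2-[(3E,7E,11E)-1-(benzenesulfonyl)-13-{[tert-butyl(dimethyl)silyl]oxy}-3,7,11-trimethyltrideca-3,7,11-trien-1-yl]-1,3,3-trimethylcyclohexan-1-ol
Product: 24 (1S,2S)-2-[(3E,7E,11E)-13-{[tert-butyl(dimethyl)silyl]oxy}-3,7,11-trimethyltrideca-3,7,11-trien-1-yl]-1,3,3-trimethylcyclohexan-1-ol
Conditions: 6% Na(Hg), Na2HPO4, MeOH/THF, −20 °C
Reagents that add atoms: none
Why: reductive desulfonylation by electron transfer cleaves the C–S bond and methanol protonates the carbanion; the hydroxyl is gamma to sulfur, so no Julia-type elimination is possible, and the buffer protects the silyl ether.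

Step 17
Reactants: 24 (1S,2S)-2-[(3E,7E,11E)-13-{[tert-butyl(dimethyl)silyl]oxy}-3,7,11-trimethyltrideca-3,7,11-trien-1-yl]-1,3,3-trimethylcyclohexan-1-ol
Product: 25 preluffariellolide A, (1S,2S)-2-[(3E,7E,11E)-13-hydroxy-3,7,11-trimethyltrideca-3,7,11-trien-1-yl]-1,3,3-trimethylcyclohexan-1-ol
Conditions: TBAF, THF, 0 °C → rt
Reagents that add atoms: none
Why: fluoride-mediated silyl ether cleavage frees the primary allylic alcohol and gives the target.

Compound list
1 | 2,2-dimethylpent-4-enoic acid | OC(=O)C(C)(C)CC=C | starting material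
2 | 3,3-dimethylhex-5-en-2-one | CC(=O)C(C)(C)CC=C | intermediate
3 | (E)-N'-(3,3-dimethylhex-5-en-2-ylidene)-2,4,6-tri(propan-2-yl)benzenesulfonohydrazide | C/C(=N\NS(=O)(=O)c1c(C(C)C)cc(C(C)C)cc1C(C)C)C(C)(C)CC=C | intermediate
4 | (3,3-dimethylhexa-1,5-dien-2-yl)lithium | [Li]C(=C)C(C)(C)CC=C | intermediate (not isolated)
5 | 4,4-dimethyl-3-methylidenehept-6-en-2-one | CC(=O)C(=C)C(C)(C)CC=C | intermediate
6 | (2R)-4,4-dimethyl-3-methylidenehept-6-en-2-ol | C[C@@H](O)C(=C)C(C)(C)CC=C | intermediate
7 | (2R)-4,4-dimethyl-3-methylidenehept-6-en-2-yl N,N-di(propan-2-yl)carbamate | C[C@@H](OC(=O)N(C(C)C)C(C)C)C(=C)C(C)(C)CC=C | intermediate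
8 | (2R)-4,4-dimethyl-3-methylidene-7-(4,4,5,5-tetramethyl-1,3,2-dioxaborolan-2-yl)heptan-2-yl N,N-di(propan-2-yl)carbamate | C[C@@H](OC(=O)N(C(C)C)C(C)C)C(=C)C(C)(C)CCCB1OC(C)(C)C(C)(C)O1 | intermediate
9 | 2-lithio derivative of 8 (Li in place of the carbinol H, configuration retained) | C[C@@]([Li])(OC(=O)N(C(C)C)C(C)C)C(=C)C(C)(C)CCCB1OC(C)(C)C(C)(C)O1 | intermediate (not isolated)
10 | lithium spiro boronate complex (seven-membered boracycle: boron bonded to the carbamate carbon, to the chain-end CH2 and to the pinacolate oxygens) | [Li+].C[C@@]1(OC(=O)N(C(C)C)C(C)C)C(=C)C(C)(C)CCC[B-]12OC(C)(C)C(C)(C)O2 | intermediate (not isolated)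
11 | 4,4,5,5-tetramethyl-2-[(1R)-1,3,3-trimethyl-2-methylidenecyclohexyl]-1,3,2-dioxaborolane | C[C@]1(B2OC(C)(C)C(C)(C)O2)CCCC(C)(C)C1=C | intermediate (not isolated)
12 | (1S)-1,3,3-trimethyl-2-methylidenecyclohexan-1-ol | C[C@]1(O)CCCC(C)(C)C1=C | intermediate
13 | dimethyl{[(1S)-1,3,3-trimethyl-2-methylidenecyclohexyl]oxy}silane | C[C@]1(O[SiH](C)C)CCCC(C)(C)C1=C | intermediate (not isolated)
14 | (3aS,7aS)-2,2,4,4,7a-pentamethyloctahydro-1,2-benzoxasilole (trans-fused; O on C7a, Si bonded to the CH2 on C3a) | C[Si]1(C)C[C@H]2C(C)(C)CCC[C@]2(C)O1 | intermediate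
15 | (1S,2R)-2-(hydroxymethyl)-1,3,3-trimethylcyclohexan-1-ol | OC[C@H]1C(C)(C)CCC[C@]1(C)O | intermediate
16 | (1S,2S)-1,3,3-trimethyl-2-[(phenylsulfanyl)methyl]cyclohexan-1-ol | c1ccccc1SC[C@H]1C(C)(C)CCC[C@]1(C)O | intermediate
17 | (1S,2S)-2-[(benzenesulfonyl)methyl]-1,3,3-trimethylcyclohexan-1-ol | O=S(=O)(C[C@H]1C(C)(C)CCC[C@]1(C)O)c1ccccc1 | intermediate
18 | (2E,6E)-farnesol, (2E,6E)-3,7,11-trimethyldodeca-2,6,10-trien-1-ol | C/C(=C\CO)CC/C=C(\C)CCC=C(C)C | starting material
19 | tert-butyl(dimethyl){[(2E,6E)-3,7,11-trimethyldodeca-2,6,10-trien-1-yl]oxy}silane | C/C(=C\CO[Si](C)(C)C(C)(C)C)CC/C=C(\C)CCC=C(C)C | intermediate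
20 | (2E,6E,10E)-12-{[tert-butyl(dimethyl)silyl]oxy}-2,6,10-trimethyldodeca-2,6,10-trien-1-ol | C/C(=C\CO[Si](C)(C)C(C)(C)C)CC/C=C(\C)CC/C=C(\C)CO | intermediate
21 | tert-butyl{[(2E,6E,10E)-12-bromo-3,7,11-trimethyldodeca-2,6,10-trien-1-yl]oxy}dimethylsilane | C/C(=C\CO[Si](C)(C)C(C)(C)C)CC/C=C(\C)CC/C=C(\C)CBr | intermediate
22 | O,C-dilithio derivative of 17 (lithium alkoxide, lithium on the sulfone-bearing carbon) | [Li]C(S(=O)(=O)c1ccccc1)[C@H]1C(C)(C)CCC[C@]1(C)O[Li] | intermediate (not isolated)
23 | (1S,2S)-2-[(3E,7E,11E)-1-(benzenesulfonyl)-13-{[tert-butyl(dimethyl)silyl]oxy}-3,7,11-trimethyltrideca-3,7,11-trien-1-yl]-1,3,3-trimethylcyclohexan-1-ol (epimers at the sulfone carbon) | C/C(=C\CO[Si](C)(C)C(C)(C)C)CC/C=C(\C)CC/C=C(\C)CC([C@H]1C(C)(C)CCC[C@]1(C)O)S(=O)(=O)c1ccccc1 | intermediate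
24 | (1S,2S)-2-[(3E,7E,11E)-13-{[tert-butyl(dimethyl)silyl]oxy}-3,7,11-trimethyltrideca-3,7,11-trien-1-yl]-1,3,3-trimethylcyclohexan-1-ol | C/C(=C\CO[Si](C)(C)C(C)(C)C)CC/C=C(\C)CC/C=C(\C)CC[C@H]1C(C)(C)CCC[C@]1(C)O | intermediate
25 | preluffariellolide A, (1S,2S)-2-[(3E,7E,11E)-13-hydroxy-3,7,11-trimethyltrideca-3,7,11-trien-1-yl]-1,3,3-trimethylcyclohexan-1-ol | C/C(=C\CO)CC/C=C(\C)CC/C=C(\C)CC[C@H]1C(C)(C)CCC[C@]1(C)O | target

Total step count: 17. Longest linear sequence: 14 steps (steps 1–11 and 15–17, from 1 to 25); steps 12–14 build the side-chain bromide.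

Steps most likely to fail

Step 7. Deprotonation by the amide base may be too slow. Boron may be captured at the CH2 end of the allyl anion or between two molecules, and configuration may erode through reversible complex formation before the shift. The fallback uses known chemistry and sets out from 7, which has no boron and can be lithiated with s-BuLi/TMEDA in Et2O at −78 °C. Borylation with 2-ethenyl-4,4,5,5-tetramethyl-1,3,2-dioxaborolane, 1,2-shift of the vinyl group on warming and NaOH/H2O2 oxidation should give (3S)-3,5,5-trimethyl-4-methylideneocta-1,7-dien-3-ol F1, by the same stereochemical course. Ring-closing metathesis of its vinyl and allyl groups with the second-generation Grubbs catalyst (CH2Cl2, 40 °C) gives (1S)-1,5,5-trimethyl-6-methylidenecyclohex-2-en-1-ol F2; the methylidene between two fully substituted carbons should stay out. Diimide (2-nitrobenzenesulfonohydrazide, Et3N) then saturates the unhindered cis ring alkene, and the route is rejoined at 12.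

Step 8. Si–H addition may stall at an alkene flanked by two fully substituted carbons, or the silyl ether may be lost by solvolysis before the platinum cycle turns over. The fallback sets out from 12. Radical addition of Se-phenyl benzenesulfonoselenoate (AIBN, benzene, 80 °C) gives (1S)-2-[(benzenesulfonyl)methyl]-1,3,3-trimethyl-2-(phenylselanyl)cyclohexan-1-ol F3. H2O2 oxidation and syn-elimination of the selenoxide, whose only beta hydrogens are on the CH2SO2Ph carbon, give the vinyl sulfone (1S)-2-[(benzenesulfonyl)methylidene]-1,3,3-trimethylcyclohexan-1-ol F4. Hydroxyl-directed hydrogenation with [Ir(cod)(PCy3)(py)]PF6 and H2 in CH2Cl2 should add hydrogen on the face of the tertiary OH, and the route is rejoined at 17.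

Step 15. Carbon–carbon bond formation at the carbanion beside the crowded ring CH may be slow, so that proton transfer to the bromide (elimination to a diene) or double alkylation competes. The fallback sets out from 15. I2, PPh3 and imidazole give (1S,2S)-2-(iodomethyl)-1,3,3-trimethylcyclohexan-1-ol F5, and TESOTf with 2,6-lutidine gives triethyl{[(1S,2S)-2-(iodomethyl)-1,3,3-trimethylcyclohexyl]oxy}silane F6. Its Grignard reagent (Mg, THF) is coupled with 21 under Li2CuCl4 catalysis at −20 °C (SN2 at the primary allylic bromide) to give the bis-silyl ether F7. TBAF removes both silyl groups, and the route is rejoined at 25.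

Further compounds
F1 | step 7 | (3S)-3,5,5-trimethyl-4-methylideneocta-1,7-dien-3-ol | C[C@](O)(C=C)C(=C)C(C)(C)CC=C
F2 | step 7 | (1S)-1,5,5-trimethyl-6-methylidenecyclohex-2-en-1-ol | C[C@]1(O)C=CCC(C)(C)C1=C
F3 | step 8 | (1S)-2-[(benzenesulfonyl)methyl]-1,3,3-trimethyl-2-(phenylselanyl)cyclohexan-1-ol (epimers at C2) | C[C@]1(O)CCCC(C)(C)C1(CS(=O)(=O)c1ccccc1)[Se]c1ccccc1
F4 | step 8 | (1S)-2-[(benzenesulfonyl)methylidene]-1,3,3-trimethylcyclohexan-1-ol | C[C@]1(O)CCCC(C)(C)C1=CS(=O)(=O)c1ccccc1
F5 | step 15 | (1S,2S)-2-(iodomethyl)-1,3,3-trimethylcyclohexan-1-ol | IC[C@H]1C(C)(C)CCC[C@]1(C)O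
F6 | step 15 | triethyl{[(1S,2S)-2-(iodomethyl)-1,3,3-trimethylcyclohexyl]oxy}silane | IC[C@H]1C(C)(C)CCC[C@]1(C)O[Si](CC)(CC)CC
F7 | step 15 | tert-butyl(dimethyl){[(2E,6E,10E)-3,7,11-trimethyl-13-[(1S,2S)-2,6,6-trimethyl-2-(triethylsilyloxy)cyclohexyl]trideca-2,6,10-trien-1-yl]oxy}silane | C/C(=C\CO[Si](C)(C)C(C)(C)C)CC/C=C(\C)CC/C=C(\C)CC[C@H]1C(C)(C)CCC[C@]1(C)O[Si](CC)(CC)CC
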